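## Structural features

The target 14 is a cyclobutane whose adjacent carbons C1 and C2 each carry the same arm, ring–C-alpha≡C-beta–(C5 of a 2,2'-bithiophene); C3 and C4 are plain methylenes. C1 and C2 are neighbouring stereocentres. The SMILES descriptors place the two arms cis, so the molecule has a mirror plane, is meso (1R,2S), and only relative configuration has to be controlled. Cis is the less stable arrangement on a four-membered ring, so any intermediate with an acidifying group directly on C1 or C2 would drift towards trans. The fragile parts are the four thiophene rings (electron-rich, open to electrophiles and strong oxidants, weak ligands for late metals, acidic free alpha C–H), the conjugated alkynes, and the cis-1,2-dialkynylcyclobutane unit itself, a 1,5-diyne on a strained ring that should not be heated. The real difficulty is building a cis-1,2-disubstituted cyclobutane with two unsaturated carbon arms without a stereochemical leak. The key step uses the fact that C-alpha–C1–C2–C-alpha' can be written as the diene of 1,2-dimethylenecyclobutane, and the two C-beta atoms with their bithiophenes as the two carbons of one diarylalkyne. Joining them gives a six-membered ring C-alpha–C1–C2–C-alpha'–C-beta'–C-beta fused to the four-membered ring, which holds the arms cis and is later cut between the two C-beta atoms.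

## Logic of the disconnections

14 to 12 (through 13). No skeletal bond is cut. The second pi bond of each C-alpha≡C-beta is taken back to a C-beta carbonyl and a C-alpha methylene. This places the carbonyls where an alkene cleavage delivers them and keeps C1 and C2 beta to the carbonyls, so they cannot epimerise. The gain is that the alkynes appear only in the last step. The forward step must enolise both ketones, eliminate twice at low temperature, and avoid an aldol reaction between the two arms.

12 to 9 (through 10 and 11). The two carbonyl carbons are rejoined as the C3=C4 double bond of a six-membered ring. This turns two separate arms into one symmetrical bicycle. The forward step needs an oxidant that cuts a tetrasubstituted diaryl alkene and spares four thiophene rings.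

9 to 8. The two cis hydrogens on C1 and C6 are removed to give the ring-fusion alkene. Both stereocentres disappear, and the stereochemical problem becomes one syn addition to a symmetrical alkene held in a six-membered ring. The forward step must reduce C1=C6 and leave C3=C4.

8 to 2 and 7. The C2–C3 and C4–C5 bonds, which are the two C-alpha–C-beta bonds of the arms, are cut in a retro-[4+2]. Every carbon of 14 then comes from two symmetrical pieces. The forward step needs cross-cycloaddition of an unactivated diene and alkyne in a one-to-one sense, and the cyclohexa-1,4-diene must not aromatise.

7 to 3 (twice) and 4 (through 5 and 6). Both C(sp)–C5(thienyl) bonds are cut. This is a standard aryl–alkyne coupling pattern and leads to two commercial compounds. The forward step must couple both ends of a two-carbon unit without alkyne homocoupling.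

2 to 1 (twice). The ring bond between the two methylene-bearing carbons and the opposite CH2–CH2 bond are cut. This is the known thermal dimerisation of 1, and the demand is only that conversion be kept low so that 2 does not react further.

## Other disconnections considered

Alternative 1: The cut is the C1–C4 ring bond of 14, made by ring contraction, with both arms shortened to one-carbon stubs tied together as a lactone.
- **Forward key step:** photolysis of 2-diazo-3-(hydroxymethyl)cyclopentan-1-one A1 would expel N2. The ring CH2 next to the carbonyl migrates to the carbene carbon (Wolff rearrangement), and the ketene is trapped by the neighbouring hydroxyl as rac-cis-3-oxabicyclo[3.2.0]heptan-2-one A2.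
- **In its favour:**
  - The rearrangement is unimolecular and predictable, and on this point it is the safer single reaction than the cobalt step.
  - A five-membered lactone can only be cis-fused to a four-membered ring, so the cis relation is fixed as firmly as by the six-membered clamp of the chosen plan (an equal point).
  - The bithiophenes would arrive last by Sonogashira coupling with 3, so no oxidation or hydrogenation would meet a thiophene. This is better than the chosen plan, whose steps 4 and 5 run with four thiophene rings present.
- **Against it here:**
  - A2 holds the ring but only two arm carbons, at different oxidation levels. The symmetry of 14 is lost and the arms must be grown one after the other.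
  - The second arm must pass through a formyl stage on the ring, cis to an alkynyl group, where the alpha C–H can epimerise to trans under basic alkyne-forming conditions. The chosen plan has no such leak.
  - A1 itself requires regioselective diazo transfer at the more hindered alpha-carbon of its ketone precursor.
- **Comparison:** on structure, the chosen key step forms two skeletal bonds and delivers every carbon of 14 in one symmetrical intermediate, whereas A2 holds the ring and two arm carbons only. On mechanism, the photochemical rearrangement is the better of the two in predictability, and the two are equal in how a fused ring enforces cis. On step economy, about ten steps would be needed against six.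

Alternative 2: The cut is the C2–C-alpha bond of one arm together with the C1–C4 ring bond.
- **Forward key step:** dimethyl 2-(3-bromopropylidene)malonate A3 would accept diethyl[(2,2'-bithiophen-5-yl)ethynyl]aluminium A4, made from 6, at its beta-carbon. The malonate enolate then displaces the primary bromide in a 4-exo-tet closure to give rac-dimethyl 2-[(2,2'-bithiophen-5-yl)ethynyl]cyclobutane-1,1-dicarboxylate A5.
- **In its favour:**
  - The ring and one finished arm come from acyclic pieces in one operation.
  - That arm enters as an alkyne, so it needs no ketone-to-alkyne conversion (better than the chosen plan).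
  - No pyrolysis and no hydrogenation selectivity problem arise (also better).
- **Against it here:**
  - A5 has one stereocentre and a geminal diester where the second arm must stand. Removing one ester creates C1 by protonation, which favours trans, the wrong relation for 14.
  - The remaining ester must then go through an epimerisable formyl stage to an alkyne and a second coupling.
  - The aluminium-bound malonate enolate is a sluggish nucleophile for a four-membered closure, and A3 can lose HBr instead.
- **Comparison:** on structure, A5 carries the ring and one complete arm but a quaternary carbon where a cis C–H is needed, while the chosen intermediate carries both arms in masked form. On mechanism, the polar two-stage sequence does not control the cis relation, whereas the chosen plan sets it by syn addition inside a ring; in bringing in a complete arm early the alternative is the equal of the chosen plan. On step economy, it would take about nine to ten steps against six and does not use the symmetry of the target.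

Alternative 3: The cut is at both ring bonds to C4 (C3–C4 and C1–C4), with C4 supplied as a sulfonyl-stabilised one-carbon unit.
- **Forward key step:** the bis-mesylate rac-1,6-bis(2,2'-bithiophen-5-yl)-4-[(methanesulfonyloxy)methyl]hexa-1,5-diyn-3-yl methanesulfonate A6 would be treated with twice-deprotonated methyl phenyl sulfone A7, which first displaces the primary mesylate. The new alpha-sulfonyl carbanion would then close on the secondary propargylic mesylate with inversion, giving rac-cis-2,3-bis[(2,2'-bithiophen-5-yl)ethynyl]cyclobutyl phenyl sulfone A8. Reductive desulfonylation would finish the synthesis.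
- **In its favour:**
  - Both arms are complete before the ring is closed.
  - Only one step follows the key step, against three in the chosen plan (better).
  - No alkene hydrogenation or oxidative cleavage is run near the thiophenes (also better).
- **Against it here:**
  - The cis relation depends on a stereodefined acyclic precursor A6 and on clean inversion at a secondary propargylic centre during a strained 4-exo-tet closure.
  - The C–H between the two leaving-group carbons of A6 is propargylic and beta to a mesylate. The strongly basic dianion can eliminate there to a conjugated enyne, attack in the SN2' sense to an allene, or epimerise the centre.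
  - The final desulfonylation must spare two arylalkynes.
- **Comparison:** on structure, A8 already holds both finished arms, which is better than the masked arms of the chosen intermediate. On mechanism, stereochemistry is carried over from an open chain through a double displacement, whereas the chosen plan creates it on a ring with a symmetrical alkene. On step economy, A6 would take five or six steps to make, so about eight to nine steps overall against six.

Key step: step 3

Remark: the stereodescriptors of the target SMILES correspond to the cis isomer (1R,2S, meso, achiral), so the route is planned for this isomer and needs relative stereocontrol only.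

## Route

Step 1
Reactants: 1 propadiene (two molecules)
Product: 2 1,2-dimethylenecyclobutane
Conditions: propadiene in N2 carrier, quartz flow tube, 500 °C, short contact time; trap at −78 °C; distillation
Reagents that add atoms: none
Why: Thermal [2+2] dimerisation of an allene: the central carbons of two molecules of 1 bond first to a bis-allyl diradical, which closes between two CH2 termini, so the two exocyclic C=CH2 groups end up on adjacent ring carbons; short contact time limits further reaction of 2 with 1, and the isomeric 1,3-dimethylenecyclobutane expected as a minor co-product has no conjugated diene and is expected to remain a spectator in step 3.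

Step 2
Reactants: 3 5-bromo-2,2'-bithiophene (2 equiv); 4 trimethylsilylacetylene (1 equiv)
Product: 7 1,2-bis(2,2'-bithiophen-5-yl)ethyne, via silylalkyne 5 (not isolated), via terminal alkyne 6 (not isolated)
Conditions: PdCl2(PPh3)2 (5 mol %), CuI (10 mol %), DBU (6 equiv), H2O (0.5 equiv), toluene, 70 °C, argon
Reagents that add atoms: none
Why: One-pot double Sonogashira coupling: zerovalent palladium formed from PdCl2(PPh3)2 with CuI couples 3 with the C–H end of 4 to give 5, the amidine base with a measured amount of water removes the silyl group, and 6 is carried by CuI onto palladium and couples with the second equivalent of 3; 2-bromothiophenes undergo oxidative addition readily, and the low standing concentration of 6 under argon suppresses oxidative homocoupling.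

Step 3
Reactants: 2 1,2-dimethylenecyclobutane; 7 1,2-bis(2,2'-bithiophen-5-yl)ethyne
Product: 8 3,4-bis(2,2'-bithiophen-5-yl)bicyclo[4.2.0]octa-1(6),3-diene
Conditions: CoBr2(Ph2PCH2CH2PPh2) (10 mol %), Zn (20 mol %), ZnI2 (20 mol %), CH2Cl2, 25 °C, argon; 2 added in portions until 7 is consumed
Reagents that add atoms: none
Why: The step is a formal [4+2] cycloaddition of one molecule of a 1,3-diene with one molecule of an unactivated internal alkyne on low-valent cobalt, the closest known reaction type being the CoBr2(Ph2PCH2CH2PPh2)/Zn/ZnI2-catalysed neutral Diels–Alder reaction of 2,3-disubstituted butadienes with diarylalkynes to cyclohexa-1,4-dienes. Zn reduces divalent cobalt to monovalent cobalt and ZnI2 abstracts halide, so that a cationic cobalt centre can bind the s-cis diene of 2 and the alkyne 7 side by side. Oxidative cyclisation joins one exocyclic CH2 to one alkyne carbon (first C-alpha–C-beta bond, C2–C3 of 8) and gives a trivalent cobalt allyl–vinyl metallacycle; reductive elimination then forms the second bond (C4–C5) and returns monovalent cobalt. The six-membered ring is closed in that reductive elimination from a seven-membered cobaltacycle, that is by annulation of two components and not by cyclisation of a tether, and the former C1–C2 single bond of 2 becomes the ring-fusion alkene C1=C6. No stereocentre is created, since C2 and C5 are CH2 groups and C1, C3, C4 and C6 are sp2. The selectivity needed is cross-cycloaddition over alkyne cyclotrimerisation and diene oligomerisation: 2 is locked s-cis and is fed in portions so that it is never the limiting partner yet never in large standing excess, the symmetrical alkyne removes any regiochemical question, and a diarylalkyne with two bulky heteroaryl groups should trimerise slowly. Stepwise bond formation on the metal also makes the reaction insensitive to the wide separation of the two CH2 termini that slows thermal cycloadditions of this diene. Aromatisation of the doubly allylic cyclohexa-1,4-diene to a benzocyclobutene is avoided by excluding oxygen and oxidants at room temperature and taking 8 into step 4 without storage; the chelating diphosphine should hold cobalt against the weakly donating thiophene sulfur.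

Step 4
Reactants: 8 3,4-bis(2,2'-bithiophen-5-yl)bicyclo[4.2.0]octa-1(6),3-diene
Product: 9 (1R,6S)-3,4-bis(2,2'-bithiophen-5-yl)bicyclo[4.2.0]oct-3-ene (cis-fused; meso)
Conditions: H2 (1 atm, stopped after 1 equiv), [Ir(cod)(PCy3)(py)]PF6 (5 mol %), CH2Cl2, 0 °C
Reagents that add atoms: none
Why: Homogeneous hydrogenation with a cationic iridium catalyst of the kind that reduces tetrasubstituted alkenes: both hydrogens go from the metal to the same face of C1=C6, so C1 and C6 are created together with their hydrogens cis (the two faces are equivalent and the product is meso); the tetraalkyl cyclobutene bond is flat, exposed and slightly strained, whereas C3=C4 is shielded by two twisted bithienyl groups, so stopping after one equivalent of H2 should leave it intact.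

Step 5
Reactants: 9 (1R,6S)-3,4-bis(2,2'-bithiophen-5-yl)bicyclo[4.2.0]oct-3-ene
Product: 12 2,2'-[(1R,2S)-cyclobutane-1,2-diyl]bis[1-(2,2'-bithiophen-5-yl)ethan-1-one] (cis; meso), via epoxide 10 (not isolated), via diol 11 (not isolated)
Conditions: dimethyldioxirane (1.05 equiv, acetone), CH2Cl2, −40 to −20 °C; evaporate; H5IO6 (1.2 equiv), THF/H2O, 0 °C
Reagents that add atoms: dimethyldioxirane, CC1(C)OO1; water, O
Why: Epoxidation of the electron-rich tetrasubstituted alkene by the neutral oxygen-transfer reagent should be far faster than S-oxidation of a thiophene and leaves no acid behind; periodic acid in aqueous THF then hydrolyses epoxide 10 to the 1,2-diol 11 and cleaves it through a cyclic periodate ester (epoxide cleavage to a dicarbonyl), cutting C3–C4 into two aryl ketones; C1 and C6 of 9 become C1 and C2 of the cyclobutane untouched and lie beta to the new carbonyls, so the cis relation cannot epimerise.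

Step 6
Reactants: 12 2,2'-[(1R,2S)-cyclobutane-1,2-diyl]bis[1-(2,2'-bithiophen-5-yl)ethan-1-one]
Product: 14 isocardopatine [(1R,2S)-1,2-bis{(2,2'-bithiophen-5-yl)ethynyl}cyclobutane; cis; meso], via bis(enol triflate) 13 (not isolated)
Conditions: LiN(iPr)2 (2.3 equiv), THF, −78 °C, slow addition of 12; PhNTf2 (2.3 equiv), −78 to 0 °C; then LiN(iPr)2 (3 equiv), −78 to −30 °C; aq. NH4Cl
Reagents that add atoms: none
Why: Enolisation is regiospecific (only the CH2 side has protons) and should give the Z-enolates typical of aryl alkyl ketones, O-triflation gives enol triflates with the vinyl H anti to the leaving group, and a second portion of amide base effects anti elimination of triflate to the aryl alkyne (ketone to alkyne through an enol triflate); slow addition of 12 to the base keeps both ketones enolised and so suppresses an intramolecular aldol between the arms, the ring C–H bonds are never acidified, any lithiation of a terminal thiophene position is undone on protonation, and the low temperature avoids alkyne-to-allene isomerisation and thermal rearrangement of the product.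

## Compound list

1 | propadiene | C=C=C | starting material
2 | 1,2-dimethylenecyclobutane | C=C1CCC1=C | intermediate
3 | 5-bromo-2,2'-bithiophene | Brc1ccc(-c2cccs2)s1 | starting material
4 | trimethylsilylacetylene | C[Si](C)(C)C#C | starting material
5 | 5-[(trimethylsilyl)ethynyl]-2,2'-bithiophene | C[Si](C)(C)C#Cc1ccc(-c2cccs2)s1 | intermediate
6 | 5-ethynyl-2,2'-bithiophene | C#Cc1ccc(-c2cccs2)s1 | intermediate
7 | 1,2-bis(2,2'-bithiophen-5-yl)ethyne | C(#Cc1ccc(-c2cccs2)s1)c1ccc(-c2cccs2)s1 | intermediate
8 | 3,4-bis(2,2'-bithiophen-5-yl)bicyclo[4.2.0]octa-1(6),3-diene | C1CC2=C1CC(c1ccc(-c3cccs3)s1)=C(c1ccc(-c3cccs3)s1)C2 | intermediate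
9 | (1R,6S)-3,4-bis(2,2'-bithiophen-5-yl)bicyclo[4.2.0]oct-3-ene (cis-fused; meso) | [C@H]12CC[C@H]1CC(c1ccc(-c3cccs3)s1)=C(c1ccc(-c3cccs3)s1)C2 | intermediate
10 | 3,5-bis(2,2'-bithiophen-5-yl)-4-oxatricyclo[5.2.0.0^3,5]nonane (cis ring fusion; epoxide on the face anti to the cyclobutane; meso) | [C@H]12CC[C@H]1C[C@]1(c3ccc(-c4cccs4)s3)O[C@]1(c1ccc(-c3cccs3)s1)C2 | intermediate
11 | 3,4-bis(2,2'-bithiophen-5-yl)bicyclo[4.2.0]octane-3,4-diol (cis ring fusion; trans-diol from anti opening of 10; racemic, one enantiomer drawn) | [C@H]12CC[C@H]1C[C@](O)(c1ccc(-c3cccs3)s1)[C@@](O)(c1ccc(-c3cccs3)s1)C2 | intermediate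
12 | 2,2'-[(1R,2S)-cyclobutane-1,2-diyl]bis[1-(2,2'-bithiophen-5-yl)ethan-1-one] (cis; meso) | O=C(C[C@@H]1CC[C@@H]1CC(=O)c1ccc(-c2cccs2)s1)c1ccc(-c2cccs2)s1 | intermediate
13 | (1R,2S)-cyclobutane-1,2-diylbis[(1Z)-1-(2,2'-bithiophen-5-yl)ethene-2,1-diyl] bis(trifluoromethanesulfonate) (cis; meso) | FC(F)(F)S(=O)(=O)O/C(c1ccc(-c2cccs2)s1)=C\[C@@H]1CC[C@@H]1/C=C(\OS(=O)(=O)C(F)(F)F)c1ccc(-c2cccs2)s1 | intermediate
14 | isocardopatine, (1R,2S)-1,2-bis[(2,2'-bithiophen-5-yl)ethynyl]cyclobutane (cis; meso) | C(#C[C@@H]1CC[C@@H]1C#Cc1ccc(-c2cccs2)s1)c1ccc(-c2cccs2)s1 | target

## Step count and least certain steps

Total: 6 steps. Longest linear sequence: 5 steps (step 1 or step 2, then steps 3 to 6).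

**Step 3 (key step).** The most likely failure is that the cobalt centre is held up by sulfur coordination, or that oxidative cyclisation with the bulky, electron-rich alkyne is slow. Diene oligomerisation or alkyne trimerisation would then take over, and the cyclohexa-1,4-diene could be dehydrogenated to the arene during handling. The fallback sets out from 2 and returns to the route at 12. It does not close the six-membered ring but attaches each arm by polar chemistry. Bromine should add 1,4 to 2 (Br2, CH2Cl2, −78 °C) to give 1,2-bis(bromomethyl)cyclobut-1-ene F1. 2-(2,2'-Bithiophen-5-yl)-1,3-dithiane F2 is made from commercial 2,2'-bithiophene-5-carbaldehyde and propane-1,3-dithiol with BF3·OEt2, then lithiated with nBuLi at −78 °C. Two equivalents alkylate the allylic bromides of F1 (Corey–Seebach umpolung) to give 1,2-bis{[2-(2,2'-bithiophen-5-yl)-1,3-dithian-2-yl]methyl}cyclobut-1-ene F3. Alkylative hydrolysis (MeI, CaCO3, MeCN/H2O) should unmask 2,2'-(cyclobut-1-ene-1,2-diyl)bis[1-(2,2'-bithiophen-5-yl)ethan-1-one] F4. Syn hydrogenation of its only alkene under the conditions of step 4 gives 12, and step 6 follows.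

**Step 4.** Three things may go wrong: over-reduction of the diaryl alkene, metal-mediated double-bond migration or dehydrogenative aromatisation (the cyclohexa-1,4-diene is itself a hydrogen donor), and inhibition of the cationic iridium centre by sulfur. The fallback sets out from 8 and returns at 9. It replaces metal catalysis by metal-free diimide reduction (2-nitrobenzenesulfonohydrazide, Et3N, CH2Cl2, 25 °C, excess). Diimide transfers both hydrogens to one face in a concerted step, prefers the unhindered strained alkene over the shielded conjugated one, and has no pathway for allylic C–H activation. This fallback makes no new compound (F0).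

**Step 5.** The risk is that acid opens the bis-thienylic epoxide, or the diol derived from it, to a stabilised cation that undergoes a pinacol-type 1,2-shift faster than glycol cleavage. Over-oxidation at thiophene sulfur is a second risk if oxidant is in excess. The fallback sets out from 9 and returns at 12 and avoids cationic intermediates. Syn dihydroxylation with OsO4 (1.1 equiv) and TMEDA in CH2Cl2 at −78 °C, with reductive work-up (aq. NaHSO3), should give 3,4-bis(2,2'-bithiophen-5-yl)bicyclo[4.2.0]octane-3,4-diol F5 (cis ring fusion, cis-diol anti to the cyclobutane). Glycol cleavage with Pb(OAc)4 and K2CO3 in CH2Cl2 at 0 °C then gives 12.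

**Step 6.** The risks are an intramolecular aldol addition of the first-formed enolate to the second ketone, S–O cleavage of a triflate by the amide base (which would return a ketone), and an incomplete second elimination. The fallback sets out from 12 and returns at 14 and avoids enolates. Hydrazine hydrate in EtOH should give the bis(hydrazone) (1R,2S)-1,2-bis[2-(2,2'-bithiophen-5-yl)-2-hydrazinylideneethyl]cyclobutane F6. Iodine with tetramethylguanidine in THF at 0 °C (Barton vinyl iodide synthesis) converts it into (1R,2S)-1,2-bis[2-(2,2'-bithiophen-5-yl)-2-iodoethenyl]cyclobutane F7. Dehydroiodination with KOtBu in THF at 0 °C gives 14.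

## Further compounds

F1 | step 3 | 1,2-bis(bromomethyl)cyclobut-1-ene | BrCC1=C(CBr)CC1
F2 | step 3 | 2-(2,2'-bithiophen-5-yl)-1,3-dithiane | C1CSC(c2ccc(-c3cccs3)s2)SC1
F3 | step 3 | 1,2-bis{[2-(2,2'-bithiophen-5-yl)-1,3-dithian-2-yl]methyl}cyclobut-1-ene | C1CC(CC2(c3ccc(-c4cccs4)s3)SCCCS2)=C1CC1(c2ccc(-c3cccs3)s2)SCCCS1
F4 | step 3 | 2,2'-(cyclobut-1-ene-1,2-diyl)bis[1-(2,2'-bithiophen-5-yl)ethan-1-one] | O=C(CC1=C(CC(=O)c2ccc(-c3cccs3)s2)CC1)c1ccc(-c2cccs2)s1
F0 | step 4 | none | none
F5 | step 5 | 3,4-bis(2,2'-bithiophen-5-yl)bicyclo[4.2.0]octane-3,4-diol (cis ring fusion; cis-diol anti to the cyclobutane; meso) | [C@H]12CC[C@H]1C[C@@](O)(c1ccc(-c3cccs3)s1)[C@@](O)(c1ccc(-c3cccs3)s1)C2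
F6 | step 6 | (1R,2S)-1,2-bis[2-(2,2'-bithiophen-5-yl)-2-hydrazinylideneethyl]cyclobutane | NN=C(C[C@@H]1CC[C@@H]1CC(=NN)c1ccc(-c2cccs2)s1)c1ccc(-c2cccs2)s1
F7 | step 6 | (1R,2S)-1,2-bis[2-(2,2'-bithiophen-5-yl)-2-iodoethenyl]cyclobutane (E/Z mixture) | IC(=C[C@@H]1CC[C@@H]1C=C(I)c1ccc(-c2cccs2)s1)c1ccc(-c2cccs2)s1
A1 | alternative 1 | 2-diazo-3-(hydroxymethyl)cyclopentan-1-one | O=C1CCC(CO)C1=[N+]=[N-]
A2 | alternative 1 | rac-cis-3-oxabicyclo[3.2.0]heptan-2-one | O=C1OC[C@@H]2CC[C@H]12
A3 | alternative 2 | dimethyl 2-(3-bromopropylidene)malonate | COC(=O)C(=CCCBr)C(=O)OC
A4 | alternative 2 | diethyl[(2,2'-bithiophen-5-yl)ethynyl]aluminium | CC[Al](CC)C#Cc1ccc(-c2cccs2)s1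
A5 | alternative 2 | rac-dimethyl 2-[(2,2'-bithiophen-5-yl)ethynyl]cyclobutane-1,1-dicarboxylate | COC(=O)C1(C(=O)OC)CC[C@H]1C#Cc1ccc(-c2cccs2)s1
A6 | alternative 3 | rac-1,6-bis(2,2'-bithiophen-5-yl)-4-[(methanesulfonyloxy)methyl]hexa-1,5-diyn-3-yl methanesulfonate | CS(=O)(=O)OC[C@@H](C#Cc1ccc(-c2cccs2)s1)[C@@H](OS(C)(=O)=O)C#Cc1ccc(-c2cccs2)s1
A7 | alternative 3 | methyl phenyl sulfone | CS(=O)(=O)c1ccccc1
A8 | alternative 3 | rac-cis-2,3-bis[(2,2'-bithiophen-5-yl)ethynyl]cyclobutyl phenyl sulfone | O=S(=O)(c1ccccc1)[C@@H]1C[C@@H](C#Cc2ccc(-c3cccs3)s2)[C@H]1C#Cc1ccc(-c2cccs2)s1
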